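The carbocycle is disconnected at C1–C2 and reconnected through oxygen between C2 and C17, so that the target derives from an achiral 17-membered propargyl allyl ether (cembrane numbering). The key step exploits the homoallylic alcohol unit O–C2–C1–C15=C17 shared by the 14-membered ring and the γ-lactone: a [2,3]-Wittig shift of the C2 carbanion forms C1–C2 across the ring, contracts 17 to 14 members, creates the C15=C17 methylene and sets both stereocentres (syn, hence the cis lactone fusion) in one operation. The precursor holds C3≡C4 as the latent C3=C4 alkene, the C1=C15 alkene with C14 cis to C17, a TBS ether at C16 and a TBDPS ether at C19.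

Key step: step 19

Numbering: C1 is the ring-fusion CH bearing C15, C2 the O–CH, C15/C16/C17 the lactone α-carbon, carbonyl and exocyclic CH2, C18/C19/C20 the carbons on C4/C8/C12.
Structure note: the contraction product 27 is a propargylic (and homoallylic) alcohol, with the hydroxyl on the carbon next to the alkyne, and its C1 substituent is a 3-silyloxyprop-1-en-2-yl group; steps 20–23 depend on this placement.
Chiral base: the amide enantiomer is chosen to remove the C2 hydrogen that leads to (1S,2R)-27; the sense is checked by Mosher ester analysis of the first run.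
Convention: metal salts formed by simple deprotonation of a numbered compound (alkoxides, the acetylide, phosphonate anions, the C2 carbanion) are treated as reactive forms of that compound and carry no number.

Step 1
Reactants: 1 pent-4-yn-1-ol
Product: 2 tert-butyldimethyl(pent-4-yn-1-yloxy)silane
Conditions: TBSCl, imidazole, CH2Cl2, 0 °C → rt
Reagents that add atoms: tert-butyldimethylsilyl chloride, CC(C)(C)[Si](C)(C)Cl
Why: Imidazole-mediated silylation of a primary alcohol; the TBS ether masks C1–OH through the organometallic steps and can later be removed next to a TBDPS ether.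

Step 2
Reactants: 2 tert-butyldimethyl(pent-4-yn-1-yloxy)silane, 3 ethylene oxide
Product: 6 (E)-7-(tert-butyldimethylsilyloxy)-4-methylhept-3-en-1-ol, via vinylalane 4 (not isolated), via lithium alanate 5 (not isolated)
Conditions: Me3Al, Cp2ZrCl2 (cat.), CH2Cl2, rt; volatiles removed; n-BuLi, THF–hexane, −78 °C; ethylene oxide, −78 °C → rt
Reagents that add atoms: trimethylaluminium, C[Al](C)C
Why: Zr-catalysed carboalumination (Negishi) adds methyl and aluminium syn across the terminal alkyne with methyl on the internal carbon, which fixes C11=C12 as E, and the derived alanate opens ethylene oxide with retention at the alkenyl carbon to append C10 and C9.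

Step 3
Reactants: 6 (E)-7-(tert-butyldimethylsilyloxy)-4-methylhept-3-en-1-ol
Product: 7 (E)-tert-butyl[(7-iodo-4-methylhept-4-en-1-yl)oxy]dimethylsilane
Conditions: I2, PPh3, imidazole, CH2Cl2, 0 °C
Reagents that add atoms: iodine, II
Why: Appel-type iodination converts the primary homoallylic alcohol into the iodide by SN2 displacement without touching the silyl ether or the alkene.

Step 4
Reactants: 7 (E)-tert-butyl[(7-iodo-4-methylhept-4-en-1-yl)oxy]dimethylsilane, 8 methyl bis(2,2,2-trifluoroethyl)phosphonoacetate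
Product: 9 methyl (E)-2-[bis(2,2,2-trifluoroethoxy)phosphoryl]-9-(tert-butyldimethylsilyloxy)-6-methylnon-5-enoate (racemic at C8)
Conditions: NaH, DMF, 0 → 50 °C, excess of 8
Reagents that add atoms: none
Why: C-alkylation (SN2) of the sodium phosphonoacetate anion by the primary iodide installs C8 with its future C19 carbon; an excess of 8 should suppress dialkylation, and the C8 stereocentre is irrelevant because it becomes sp2 in step 8.

Step 5
Reactants: 10 prop-2-yn-1-ol
Product: 11 1-methoxy-4-[(prop-2-yn-1-yloxy)methyl]benzene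
Conditions: NaH, PMBCl, n-Bu4NI (cat.), THF–DMF, 0 °C → rt
Reagents that add atoms: 4-methoxybenzyl chloride, COc1ccc(CCl)cc1
Why: Williamson etherification gives a PMB ether that survives base, hydride and silylation and is removable oxidatively.

Step 6
Reactants: 11 1-methoxy-4-[(prop-2-yn-1-yloxy)methyl]benzene, 12 oxetane
Product: 13 6-[(4-methoxybenzyl)oxy]hex-4-yn-1-ol
Conditions: n-BuLi, THF, −78 °C; BF3·OEt2; oxetane, −78 °C
Reagents that add atoms: none
Why: The lithium acetylide opens BF3-activated oxetane by SN2 attack at CH2, delivering C5–C7 with the C7 hydroxyl in one step.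

Step 7
Reactants: 13 6-[(4-methoxybenzyl)oxy]hex-4-yn-1-ol
Product: 14 6-[(4-methoxybenzyl)oxy]hex-4-ynal
Conditions: Dess–Martin periodinane, NaHCO3, CH2Cl2, 0 °C → rt
Reagents that add atoms: none
Why: Dess–Martin oxidation of a primary alcohol to the aldehyde under buffered, neutral conditions compatible with the PMB ether and the alkyne.

Step 8
Reactants: 9 methyl (E)-2-[bis(2,2,2-trifluoroethoxy)phosphoryl]-9-(tert-butyldimethylsilyloxy)-6-methylnon-5-enoate, 14 6-[(4-methoxybenzyl)oxy]hex-4-ynal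
Product: 15 methyl (2Z)-2-[(3E)-7-(tert-butyldimethylsilyloxy)-4-methylhept-3-en-1-yl]-8-[(4-methoxybenzyl)oxy]oct-2-en-6-ynoate
Conditions: KHMDS, 18-crown-6, THF, −78 °C; then 14
Reagents that add atoms: none
Why: Still–Gennari olefination: the trifluoroethyl phosphonate under dissociating conditions should eliminate kinetically from the syn adduct, placing the ester (C19) cis to C6, which is the geometry required at C7=C8.

Step 9
Reactants: 15 methyl (2Z)-2-[(3E)-7-(tert-butyldimethylsilyloxy)-4-methylhept-3-en-1-yl]-8-[(4-methoxybenzyl)oxy]oct-2-en-6-ynoate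
Product: 16 (2Z)-2-[(3E)-7-(tert-butyldimethylsilyloxy)-4-methylhept-3-en-1-yl]-8-[(4-methoxybenzyl)oxy]oct-2-en-6-yn-1-ol
Conditions: DIBAL-H, CH2Cl2, −78 °C; Rochelle salt
Reagents that add atoms: none
Why: DIBAL reduces the enoate 1,2 to the allylic alcohol at low temperature without isomerising the trisubstituted alkene or touching the ethers.

Step 10
Reactants: 16 (2Z)-2-[(3E)-7-(tert-butyldimethylsilyloxy)-4-methylhept-3-en-1-yl]-8-[(4-methoxybenzyl)oxy]oct-2-en-6-yn-1-ol
Product: 17 tert-butyl{[(4E,8Z)-8-[(tert-butyldiphenylsilyloxy)methyl]-14-[(4-methoxybenzyl)oxy]-4-methyltetradeca-4,8-dien-12-yn-1-yl]oxy}dimethylsilane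
Conditions: TBDPSCl, imidazole, DMF, rt
Reagents that add atoms: tert-butyldiphenylsilyl chloride, CC(C)(C)[Si](Cl)(c1ccccc1)c1ccccc1
Why: Silylation of the primary allylic alcohol as the robust TBDPS ether, which has to last until step 24.

Step 11
Reactants: 17 tert-butyl{[(4E,8Z)-8-[(tert-butyldiphenylsilyloxy)methyl]-14-[(4-methoxybenzyl)oxy]-4-methyltetradeca-4,8-dien-12-yn-1-yl]oxy}dimethylsilane
Product: 18 (4E,8Z)-8-[(tert-butyldiphenylsilyloxy)methyl]-14-[(4-methoxybenzyl)oxy]-4-methyltetradeca-4,8-dien-12-yn-1-ol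
Conditions: PPTS (cat.), MeOH, rt
Reagents that add atoms: none
Why: Acid-catalysed methanolysis (selective desilylation) removes the primary alkyl TBS ether far faster than the bulkier TBDPS ether, and the PMB ether is inert.

Step 12
Reactants: 18 (4E,8Z)-8-[(tert-butyldiphenylsilyloxy)methyl]-14-[(4-methoxybenzyl)oxy]-4-methyltetradeca-4,8-dien-12-yn-1-ol
Product: 19 (4E,8Z)-8-[(tert-butyldiphenylsilyloxy)methyl]-14-[(4-methoxybenzyl)oxy]-4-methyltetradeca-4,8-dien-12-ynal
Conditions: Dess–Martin periodinane, NaHCO3, CH2Cl2, 0 °C → rt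
Reagents that add atoms: none
Why: Dess–Martin oxidation gives the C1 aldehyde needed for C–C bond formation at C1.

Step 13
Reactants: 19 (4E,8Z)-8-[(tert-butyldiphenylsilyloxy)methyl]-14-[(4-methoxybenzyl)oxy]-4-methyltetradeca-4,8-dien-12-ynal, 20 methyl acrylate
Product: 21 methyl (6E,10Z)-10-[(tert-butyldiphenylsilyloxy)methyl]-3-hydroxy-16-[(4-methoxybenzyl)oxy]-6-methyl-2-methylidenehexadeca-6,10-dien-14-ynoate (racemic at C1)
Conditions: DABCO, methyl acrylate (excess), MeOH, rt, several days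
Reagents that add atoms: none
Why: Baylis–Hillman reaction: the DABCO–acrylate zwitterion adds to the aldehyde and the amine is eliminated, attaching C15 (with C16 as ester and C17 as methylene) to C1; the new carbinol centre is racemic and is erased in step 14.

Step 14
Reactants: 21 methyl (6E,10Z)-10-[(tert-butyldiphenylsilyloxy)methyl]-3-hydroxy-16-[(4-methoxybenzyl)oxy]-6-methyl-2-methylidenehexadeca-6,10-dien-14-ynoate
Product: 22 methyl (2Z,6E,10Z)-2-(bromomethyl)-10-[(tert-butyldiphenylsilyloxy)methyl]-16-[(4-methoxybenzyl)oxy]-6-methylhexadeca-2,6,10-trien-14-ynoate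
Conditions: NBS, Me2S, CH2Cl2, 0 °C → rt
Reagents that add atoms: N-bromosuccinimide, O=C1CCC(=O)N1Br
Why: Corey–Kim-type bromination with allylic transposition: bromide displaces the alkoxysulfonium ion in an SN2′ sense, and the ester should direct formation of the isomer with C14 trans to CO2Me, i.e. cis to the CH2Br carbon C17.

Step 15
Reactants: 22 methyl (2Z,6E,10Z)-2-(bromomethyl)-10-[(tert-butyldiphenylsilyloxy)methyl]-16-[(4-methoxybenzyl)oxy]-6-methylhexadeca-2,6,10-trien-14-ynoate
Product: 23 (2Z,6E,10Z)-2-(bromomethyl)-10-[(tert-butyldiphenylsilyloxy)methyl]-16-[(4-methoxybenzyl)oxy]-6-methylhexadeca-2,6,10-trien-14-yn-1-ol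
Conditions: DIBAL-H, CH2Cl2, −78 °C; Rochelle salt; used at once
Reagents that add atoms: none
Why: DIBAL at −78 °C reduces the conjugated ester to the primary alcohol much faster than it displaces an allylic bromide, as in the known reduction of 2-(bromomethyl)acrylates, and the alkene geometry is untouched.

Step 16
Reactants: 23 (2Z,6E,10Z)-2-(bromomethyl)-10-[(tert-butyldiphenylsilyloxy)methyl]-16-[(4-methoxybenzyl)oxy]-6-methylhexadeca-2,6,10-trien-14-yn-1-ol
Product: 24 tert-butyl{[(2Z,6E,10Z)-2-(bromomethyl)-10-[(tert-butyldiphenylsilyloxy)methyl]-16-[(4-methoxybenzyl)oxy]-6-methylhexadeca-2,6,10-trien-14-yn-1-yl]oxy}dimethylsilane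
Conditions: TBSOTf, 2,6-lutidine, CH2Cl2, −78 °C
Reagents that add atoms: tert-butyldimethylsilyl trifluoromethanesulfonate, CC(C)(C)[Si](C)(C)OS(=O)(=O)C(F)(F)F
Why: Silylation with the silyl triflate and the hindered, non-nucleophilic base 2,6-lutidine protects C16–OH at −78 °C without the base being alkylated by the allylic bromide.

Step 17
Reactants: 24 tert-butyl{[(2Z,6E,10Z)-2-(bromomethyl)-10-[(tert-butyldiphenylsilyloxy)methyl]-16-[(4-methoxybenzyl)oxy]-6-methylhexadeca-2,6,10-trien-14-yn-1-yl]oxy}dimethylsilane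
Product: 25 (6Z,10E,14Z)-16-bromo-15-[(tert-butyldimethylsilyloxy)methyl]-7-[(tert-butyldiphenylsilyloxy)methyl]-11-methylhexadeca-6,10,14-trien-2-yn-1-ol
Conditions: DDQ, CH2Cl2/pH 7 buffer, 0 °C
Reagents that add atoms: none
Why: Oxidative PMB cleavage: DDQ oxidises the electron-rich benzyl ether to a hemiacetal that collapses to the C2 alcohol, while silyl ethers, the allylic bromide and the isolated alkenes are inert.

Step 18
Reactants: 25 (6Z,10E,14Z)-16-bromo-15-[(tert-butyldimethylsilyloxy)methyl]-7-[(tert-butyldiphenylsilyloxy)methyl]-11-methylhexadeca-6,10,14-trien-2-yn-1-ol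
Product: 26 (3E,7E,11Z)-3-[(tert-butyldimethylsilyloxy)methyl]-11-[(tert-butyldiphenylsilyloxy)methyl]-7-methyl-1-oxacycloheptadeca-3,7,11-trien-15-yne (17-membered ether, O between C2 and C17)
Conditions: NaH, THF, 45 °C, syringe-pump addition of 25, final ca. 3 mM
Reagents that add atoms: none
Why: Intramolecular Williamson etherification under high dilution: the unhindered primary propargylic alkoxide displaces the primary allylic bromide by SN2 (no β-hydrogen for E2, and SN2′ would have to attack the substituted C1), closing the 17-membered ether with the alkene geometry intact.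

Step 19
Reactants: 26 (3E,7E,11Z)-3-[(tert-butyldimethylsilyloxy)methyl]-11-[(tert-butyldiphenylsilyloxy)methyl]-7-methyl-1-oxacycloheptadeca-3,7,11-trien-15-yne
Product: 27 (1R,6Z,10E,14S)-14-[3-(tert-butyldimethylsilyloxy)prop-1-en-2-yl]-7-[(tert-butyldiphenylsilyloxy)methyl]-11-methylcyclotetradeca-6,10-dien-2-yn-1-ol (cembrane 1S,2R; C1/C2 syn)
Conditions: C2-symmetric lithium bis(1-phenylethyl)amide (from the amine and n-BuLi) of the handedness required for 27, THF, −78 → −25 °C; H2O quench at −25 °C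
Reagents that add atoms: none
Why: The amide removes one of the two enantiotopic C2 hydrogens (the most acidic site, propargylic and α to oxygen), and the C2 carbanion attacks C1 through a five-membered envelope transition state (C2–O–C17–C15–C1) while O–C17 breaks and the π bond moves to C15=C17, i.e. a [2,3]-Wittig rearrangement. The closest known reaction type is the [2,3]-Wittig ring contraction of macrocyclic propargyl allyl ethers with achiral or chiral lithium amide bases. The 14-membered carbocycle is closed by transannular C1–C2 bond formation inside the 17-membered ether (ring contraction 17 → 14), so no separate high-dilution carbocyclisation is needed. The syn C1/C2 relationship (both ring hydrogens on the same side) should follow from the alkene geometry, C14 cis to C17, combined with the exo position of the alkynyl arm in the envelope; the absolute configuration should come from the chiral amide, which distinguishes the two C2 hydrogens and stays associated with lithium during the fast shift. The step needs site selectivity for C2 over the allylic C17 and for [2,3] over [1,2] shift, which the propargylic acidity and the low temperature should secure; the degree of enantiocontrol on a 17-membered ether is the uncertain point of the route.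

Step 20
Reactants: 27 (1R,6Z,10E,14S)-14-[3-(tert-butyldimethylsilyloxy)prop-1-en-2-yl]-7-[(tert-butyldiphenylsilyloxy)methyl]-11-methylcyclotetradeca-6,10-dien-2-yn-1-ol
Product: 29 (1R,2Z,6Z,10E,14S)-14-[3-(tert-butyldimethylsilyloxy)prop-1-en-2-yl]-7-[(tert-butyldiphenylsilyloxy)methyl]-3-iodo-11-methylcyclotetradeca-2,6,10-trien-1-ol, via cyclic alkenylalanate 28 (not isolated)
Conditions: Red-Al, THF, 0 °C → rt; EtOAc, −78 °C; I2, THF, −78 → 0 °C
Reagents that add atoms: iodine, II
Why: Hydroxyl-directed trans-hydroalumination of the propargylic alcohol: the alkoxyaluminium hydride delivers hydride to C3 intramolecularly and forms the five-membered alkenylalanate with Al on C4 cis to C2, and iodinolysis with retention gives the (Z)-iodoalkene with the ring carbons C2 and C5 trans.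

Step 21
Reactants: 29 (1R,2Z,6Z,10E,14S)-14-[3-(tert-butyldimethylsilyloxy)prop-1-en-2-yl]-7-[(tert-butyldiphenylsilyloxy)methyl]-3-iodo-11-methylcyclotetradeca-2,6,10-trien-1-ol
Product: 30 (1S,2E,6Z,10E,14S)-14-[3-(tert-butyldimethylsilyloxy)prop-1-en-2-yl]-7-[(tert-butyldiphenylsilyloxy)methyl]-3,11-dimethylcyclotetradeca-2,6,10-trien-1-ol
Conditions: MeZnCl (excess), Pd(PPh3)4 (cat.), THF, rt → 45 °C
Reagents that add atoms: methylzinc chloride, C[Zn]Cl
Why: Negishi coupling: oxidative addition, transmetallation and reductive elimination proceed with retention, turning C4–I into C4–CH3 (C18) and fixing C3=C4 as E; the zinc alkoxide of C2–OH is tolerated, and the descriptor at C2 changes only through CIP priorities.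

Step 22
Reactants: 30 (1S,2E,6Z,10E,14S)-14-[3-(tert-butyldimethylsilyloxy)prop-1-en-2-yl]-7-[(tert-butyldiphenylsilyloxy)methyl]-3,11-dimethylcyclotetradeca-2,6,10-trien-1-ol
Product: 31 (1S,2E,6Z,10E,14S)-7-[(tert-butyldiphenylsilyloxy)methyl]-14-(3-hydroxyprop-1-en-2-yl)-3,11-dimethylcyclotetradeca-2,6,10-trien-1-ol
Conditions: HF·pyridine, pyridine, THF, 0 °C
Reagents that add atoms: none
Why: Selective desilylation: buffered HF·pyridine cleaves the primary TBS ether much faster than the primary TBDPS ether, and the weakly acidic medium should spare the ionisable allylic C2 alcohol.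

Step 23
Reactants: 31 (1S,2E,6Z,10E,14S)-7-[(tert-butyldiphenylsilyloxy)methyl]-14-(3-hydroxyprop-1-en-2-yl)-3,11-dimethylcyclotetradeca-2,6,10-trien-1-ol
Product: 34 (1S,2S)-19-(tert-butyldiphenylsilyloxy)cembra-3E,7Z,11E,15(17)-tetraen-16,2-olide (cis-fused), via hydroxy enal 32 (not isolated), via lactol 33 (not isolated)
Conditions: TEMPO (cat.), PhI(OAc)2, CH2Cl2, rt
Reagents that add atoms: none
Why: Oxidative lactonisation of a 1,4-diol: TEMPO/PhI(OAc)2 oxidises the primary allylic alcohol selectively to the enal, the C2 hydroxyl closes the five-membered lactol and a second oxidation gives the α-methylene-γ-lactone; the cis fusion follows from the untouched syn C1/C2 configuration.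

Step 24
Reactants: 34 (1S,2S)-19-(tert-butyldiphenylsilyloxy)cembra-3E,7Z,11E,15(17)-tetraen-16,2-olide
Product: 35 (1S,2S)-19-hydroxycembra-3E,7Z,11E,15(17)-tetraen-16,2-olide
Conditions: HF·pyridine, THF, 0 °C → rt
Reagents that add atoms: none
Why: Desilylation with HF·pyridine removes the remaining TBDPS ether under non-basic conditions, avoiding conjugate addition to or isomerisation of the α-methylene lactone.

Step 25
Reactants: 35 (1S,2S)-19-hydroxycembra-3E,7Z,11E,15(17)-tetraen-16,2-olide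
Product: 36 CNP0158848.2, (1S,2S)-19-acetoxycembra-3E,7Z,11E,15(17)-tetraen-16,2-olide
Conditions: Ac2O, pyridine, DMAP (cat.), CH2Cl2, 0 °C
Reagents that add atoms: acetic anhydride, CC(=O)OC(C)=O
Why: DMAP-catalysed acylation of the primary allylic alcohol with acetic anhydride gives the C19 acetate without affecting the lactone.

Compound list
1 | pent-4-yn-1-ol | C#CCCCO | starting material
2 | tert-butyldimethyl(pent-4-yn-1-yloxy)silane | C#CCCCO[Si](C)(C)C(C)(C)C | intermediate
3 | ethylene oxide | C1CO1 | starting material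
4 | (E)-[5-(tert-butyldimethylsilyloxy)-2-methylpent-1-en-1-yl]dimethylalane (vinylalane) | C[Al](C)/C=C(\C)CCCO[Si](C)(C)C(C)(C)C | intermediate
5 | lithium butyl[(E)-5-(tert-butyldimethylsilyloxy)-2-methylpent-1-en-1-yl]dimethylalanate | [Li+].CCCC[Al-](C)(C)/C=C(\C)CCCO[Si](C)(C)C(C)(C)C | intermediate
6 | (E)-7-(tert-butyldimethylsilyloxy)-4-methylhept-3-en-1-ol | OCC/C=C(\C)CCCO[Si](C)(C)C(C)(C)C | intermediate
7 | (E)-tert-butyl[(7-iodo-4-methylhept-4-en-1-yl)oxy]dimethylsilane | ICC/C=C(\C)CCCO[Si](C)(C)C(C)(C)C | intermediate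
8 | methyl bis(2,2,2-trifluoroethyl)phosphonoacetate | COC(=O)CP(=O)(OCC(F)(F)F)OCC(F)(F)F | starting material
9 | methyl (E)-2-[bis(2,2,2-trifluoroethoxy)phosphoryl]-9-(tert-butyldimethylsilyloxy)-6-methylnon-5-enoate, racemic | COC(=O)C(CC/C=C(\C)CCCO[Si](C)(C)C(C)(C)C)P(=O)(OCC(F)(F)F)OCC(F)(F)F | intermediate
10 | prop-2-yn-1-ol | C#CCO | starting material
11 | 1-methoxy-4-[(prop-2-yn-1-yloxy)methyl]benzene | C#CCOCc1ccc(OC)cc1 | intermediate
12 | oxetane | C1COC1 | starting material
13 | 6-[(4-methoxybenzyl)oxy]hex-4-yn-1-ol | OCCCC#CCOCc1ccc(OC)cc1 | intermediate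
14 | 6-[(4-methoxybenzyl)oxy]hex-4-ynal | O=CCCC#CCOCc1ccc(OC)cc1 | intermediate
15 | methyl (2Z)-2-[(3E)-7-(tert-butyldimethylsilyloxy)-4-methylhept-3-en-1-yl]-8-[(4-methoxybenzyl)oxy]oct-2-en-6-ynoate | CC(C)(C)[Si](C)(C)OCCC/C(C)=C/CC/C(C(=O)OC)=C/CCC#CCOCc1ccc(OC)cc1 | intermediate
16 | (2Z)-2-[(3E)-7-(tert-butyldimethylsilyloxy)-4-methylhept-3-en-1-yl]-8-[(4-methoxybenzyl)oxy]oct-2-en-6-yn-1-ol | CC(C)(C)[Si](C)(C)OCCC/C(C)=C/CC/C(CO)=C/CCC#CCOCc1ccc(OC)cc1 | intermediate
17 | tert-butyl{[(4E,8Z)-8-[(tert-butyldiphenylsilyloxy)methyl]-14-[(4-methoxybenzyl)oxy]-4-methyltetradeca-4,8-dien-12-yn-1-yl]oxy}dimethylsilane | CC(C)(C)[Si](C)(C)OCCC/C(C)=C/CC/C(CO[Si](c1ccccc1)(c1ccccc1)C(C)(C)C)=C/CCC#CCOCc1ccc(OC)cc1 | intermediate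
18 | (4E,8Z)-8-[(tert-butyldiphenylsilyloxy)methyl]-14-[(4-methoxybenzyl)oxy]-4-methyltetradeca-4,8-dien-12-yn-1-ol | OCCC/C(C)=C/CC/C(CO[Si](c1ccccc1)(c1ccccc1)C(C)(C)C)=C/CCC#CCOCc1ccc(OC)cc1 | intermediate
19 | (4E,8Z)-8-[(tert-butyldiphenylsilyloxy)methyl]-14-[(4-methoxybenzyl)oxy]-4-methyltetradeca-4,8-dien-12-ynal | O=CCC/C(C)=C/CC/C(CO[Si](c1ccccc1)(c1ccccc1)C(C)(C)C)=C/CCC#CCOCc1ccc(OC)cc1 | intermediate
20 | methyl acrylate | C=CC(=O)OC | starting material
21 | methyl (6E,10Z)-10-[(tert-butyldiphenylsilyloxy)methyl]-3-hydroxy-16-[(4-methoxybenzyl)oxy]-6-methyl-2-methylidenehexadeca-6,10-dien-14-ynoate, racemic | C=C(C(=O)OC)C(O)CC/C(C)=C/CC/C(CO[Si](c1ccccc1)(c1ccccc1)C(C)(C)C)=C/CCC#CCOCc1ccc(OC)cc1 | intermediate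
22 | methyl (2Z,6E,10Z)-2-(bromomethyl)-10-[(tert-butyldiphenylsilyloxy)methyl]-16-[(4-methoxybenzyl)oxy]-6-methylhexadeca-2,6,10-trien-14-ynoate | COC(=O)/C(CBr)=C/CC/C(C)=C/CC/C(CO[Si](c1ccccc1)(c1ccccc1)C(C)(C)C)=C/CCC#CCOCc1ccc(OC)cc1 | intermediate
23 | (2Z,6E,10Z)-2-(bromomethyl)-10-[(tert-butyldiphenylsilyloxy)methyl]-16-[(4-methoxybenzyl)oxy]-6-methylhexadeca-2,6,10-trien-14-yn-1-ol | OC/C(CBr)=C/CC/C(C)=C/CC/C(CO[Si](c1ccccc1)(c1ccccc1)C(C)(C)C)=C/CCC#CCOCc1ccc(OC)cc1 | intermediate
24 | tert-butyl{[(2Z,6E,10Z)-2-(bromomethyl)-10-[(tert-butyldiphenylsilyloxy)methyl]-16-[(4-methoxybenzyl)oxy]-6-methylhexadeca-2,6,10-trien-14-yn-1-yl]oxy}dimethylsilane | CC(C)(C)[Si](C)(C)OC/C(CBr)=C/CC/C(C)=C/CC/C(CO[Si](c1ccccc1)(c1ccccc1)C(C)(C)C)=C/CCC#CCOCc1ccc(OC)cc1 | intermediate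
25 | (6Z,10E,14Z)-16-bromo-15-[(tert-butyldimethylsilyloxy)methyl]-7-[(tert-butyldiphenylsilyloxy)methyl]-11-methylhexadeca-6,10,14-trien-2-yn-1-ol | CC(C)(C)[Si](C)(C)OC/C(CBr)=C/CC/C(C)=C/CC/C(CO[Si](c1ccccc1)(c1ccccc1)C(C)(C)C)=C/CCC#CCO | intermediate
26 | (3E,7E,11Z)-3-[(tert-butyldimethylsilyloxy)methyl]-11-[(tert-butyldiphenylsilyloxy)methyl]-7-methyl-1-oxacycloheptadeca-3,7,11-trien-15-yne | O1CC#CCC/C=C(\CO[Si](c2ccccc2)(c2ccccc2)C(C)(C)C)CC/C=C(\C)CC/C=C(/CO[Si](C)(C)C(C)(C)C)C1 | intermediate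
27 | (1R,6Z,10E,14S)-14-[3-(tert-butyldimethylsilyloxy)prop-1-en-2-yl]-7-[(tert-butyldiphenylsilyloxy)methyl]-11-methylcyclotetradeca-6,10-dien-2-yn-1-ol | C=C(CO[Si](C)(C)C(C)(C)C)[C@@H]1CC/C(C)=C/CC/C(CO[Si](c2ccccc2)(c2ccccc2)C(C)(C)C)=C/CCC#C[C@@H]1O | intermediate
28 | sodium cyclic alkenylalanate of 27 (five-membered O–Al–C4=C3–C2 ring, Al bearing two 2-methoxyethoxy groups) | [Na+].C=C(CO[Si](C)(C)C(C)(C)C)[C@@H]1CC/C(C)=C/CC/C(CO[Si](c2ccccc2)(c2ccccc2)C(C)(C)C)=C/CC/C3=C/[C@@H]1O[Al-]3(OCCOC)OCCOC | intermediate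
29 | (1R,2Z,6Z,10E,14S)-14-[3-(tert-butyldimethylsilyloxy)prop-1-en-2-yl]-7-[(tert-butyldiphenylsilyloxy)methyl]-3-iodo-11-methylcyclotetradeca-2,6,10-trien-1-ol | C=C(CO[Si](C)(C)C(C)(C)C)[C@@H]1CC/C(C)=C/CC/C(CO[Si](c2ccccc2)(c2ccccc2)C(C)(C)C)=C/CC/C(I)=C/[C@@H]1O | intermediate
30 | (1S,2E,6Z,10E,14S)-14-[3-(tert-butyldimethylsilyloxy)prop-1-en-2-yl]-7-[(tert-butyldiphenylsilyloxy)methyl]-3,11-dimethylcyclotetradeca-2,6,10-trien-1-ol | C=C(CO[Si](C)(C)C(C)(C)C)[C@@H]1CC/C(C)=C/CC/C(CO[Si](c2ccccc2)(c2ccccc2)C(C)(C)C)=C/CC/C(C)=C/[C@@H]1O | intermediate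
31 | (1S,2E,6Z,10E,14S)-7-[(tert-butyldiphenylsilyloxy)methyl]-14-(3-hydroxyprop-1-en-2-yl)-3,11-dimethylcyclotetradeca-2,6,10-trien-1-ol | C=C(CO)[C@@H]1CC/C(C)=C/CC/C(CO[Si](c2ccccc2)(c2ccccc2)C(C)(C)C)=C/CC/C(C)=C/[C@@H]1O | intermediate
32 | hydroxy enal: 2-[(1S,2S,3E,7Z,11E)-8-[(tert-butyldiphenylsilyloxy)methyl]-2-hydroxy-4,12-dimethylcyclotetradeca-3,7,11-trien-1-yl]prop-2-enal | C=C(C=O)[C@@H]1CC/C(C)=C/CC/C(CO[Si](c2ccccc2)(c2ccccc2)C(C)(C)C)=C/CC/C(C)=C/[C@@H]1O | intermediate
33 | lactol of 32 (C16 hemiacetal, both C16 epimers) | C=C1C(O)O[C@H]2/C=C(\C)CC/C=C(\CO[Si](c3ccccc3)(c3ccccc3)C(C)(C)C)CC/C=C(\C)CC[C@@H]12 | intermediate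
34 | (1S,2S)-19-(tert-butyldiphenylsilyloxy)cembra-3E,7Z,11E,15(17)-tetraen-16,2-olide | C=C1C(=O)O[C@H]2/C=C(\C)CC/C=C(\CO[Si](c3ccccc3)(c3ccccc3)C(C)(C)C)CC/C=C(\C)CC[C@@H]12 | intermediate
35 | (1S,2S)-19-hydroxycembra-3E,7Z,11E,15(17)-tetraen-16,2-olide | C=C1C(=O)O[C@H]2/C=C(\C)CC/C=C(\CO)CC/C=C(\C)CC[C@@H]12 | intermediate
36 | CNP0158848.2, (1S,2S)-19-acetoxycembra-3E,7Z,11E,15(17)-tetraen-16,2-olide | C=C1C(=O)O[C@H]2/C=C(\C)CC/C=C(\COC(C)=O)CC/C=C(\C)CC[C@@H]12 | target

Total step count: 25. Longest linear sequence: 22 steps (steps 1–4 and 8–25, from pent-4-yn-1-ol); the aldehyde branch (steps 5–7) has 3 steps.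

Steps most likely to fail

Step 19. The chiral amide may distinguish the two C2 hydrogens poorly on this flexible 17-membered ring, giving low enantiomeric excess, and some [1,2]-shift may compete. The fallback sets out from 26 and comes back at 27. Rearrangement with n-BuLi in THF–hexane (−78 → −20 °C) should give the syn alcohol as a racemate, i.e. 27 together with its mirror image, enantiomeric alcohol F1. Esterification of the mixture with (S)-2-methoxy-2-phenylacetic acid (DCC, DMAP, CH2Cl2) gives two diastereomers, mandelate F2 (from 27) and mandelate F3 (from F1), which are separated by chromatography. Hydrolysis of F2 (LiOH, THF/MeOH/H2O) returns enantiopure 27; its configuration is assigned from the O-methylmandelate shifts.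

Step 18. Intermolecular etherification may outrun ring closure and give oligomers, or the base may isomerise the propargyl ether to an allenyl ether. The fallback sets out from 24 and comes back at 26, and closes the ring at the alkyne instead of at oxygen. Intermolecular Williamson etherification of 24 with but-2-yn-1-ol (NaH, THF, 0 °C → rt) gives diyne F4. Ring-closing alkyne metathesis of F4 (molybdenum alkylidyne tris(triphenylsilanolate) catalyst, toluene, 5 Å molecular sieves, ca. 2 mM, rt → 60 °C) joins the propargyl ether carbon C3 to C4 and should give 26. The expelled alkyne is an involatile PMB butynyl ether, so the closure relies on dilution; alkenes and silyl ethers are inert to the catalyst.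

Step 13. The amine-catalysed addition may stall with this lipophilic, enolisable aldehyde, with aldol self-condensation competing over the long reaction time. The fallback sets out from 19 and comes back at 21, and replaces catalysis by a preformed nucleophile. Hydroalumination of methyl propiolate with DIBAL-H/NMO (THF, 0 °C) gives the α-metallated acrylate, vinylalane F5, which adds to aldehyde 19 at 0 °C → rt and gives 21 after aqueous work-up.

Further compounds
F1 | step 19 | (1S,6Z,10E,14R)-14-[3-(tert-butyldimethylsilyloxy)prop-1-en-2-yl]-7-[(tert-butyldiphenylsilyloxy)methyl]-11-methylcyclotetradeca-6,10-dien-2-yn-1-ol (enantiomer of 27) | C=C(CO[Si](C)(C)C(C)(C)C)[C@H]1CC/C(C)=C/CC/C(CO[Si](c2ccccc2)(c2ccccc2)C(C)(C)C)=C/CCC#C[C@H]1O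
F2 | step 19 | (S)-2-methoxy-2-phenylacetate of 27 | C=C(CO[Si](C)(C)C(C)(C)C)[C@@H]1CC/C(C)=C/CC/C(CO[Si](c2ccccc2)(c2ccccc2)C(C)(C)C)=C/CCC#C[C@@H]1OC(=O)[C@@H](OC)c3ccccc3
F3 | step 19 | (S)-2-methoxy-2-phenylacetate of F1 | C=C(CO[Si](C)(C)C(C)(C)C)[C@H]1CC/C(C)=C/CC/C(CO[Si](c2ccccc2)(c2ccccc2)C(C)(C)C)=C/CCC#C[C@H]1OC(=O)[C@@H](OC)c3ccccc3
F4 | step 18 | but-2-yn-1-yl ether of the C17 alcohol (24 with Br replaced by but-2-yn-1-yloxy; acyclic diyne) | CC(C)(C)[Si](C)(C)OC/C(COCC#CC)=C/CC/C(C)=C/CC/C(CO[Si](c1ccccc1)(c1ccccc1)C(C)(C)C)=C/CCC#CCOCc1ccc(OC)cc1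
F5 | step 13 | [1-(methoxycarbonyl)ethenyl]bis(2-methylpropyl)alane | C=C(C(=O)OC)[Al](CC(C)C)CC(C)C
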